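**Retrosynthetic overview**
- The target ⇒ (aromatic [3,3] shift) the 4'-O-prenyl ether of 2'-hydroxygenistein ⇒ (C4'–O bond, the key bond) 2'-hydroxygenistein + prenyl bromide; alkylation and rearrangement run in one flask.
- 2'-Hydroxygenistein ⇒ 5,7-dihydroxy-2',4'-dimethoxyisoflavone (O-demethylation).
- Pyranone ring C ⇒ O1–C2 ring closure of an enaminone built from a deoxybenzoin and one carbon of DMF; deoxybenzoin ⇒ phloroglucinol + 2,4-dimethoxyphenylacetic acid (C-acylation).
- Ring order: rings A and B are bought as benzenes; ring C is the only ring made (step 1); the reverse-prenyl side chain comes last.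

Assumption: the target has no stereocentre and no stereogenic double bond, so the compound itself is the "single enantiomer" and no asymmetric step is needed.

**Route**

Step 1
Reactants: 1 phloroglucinol; 2 2,4-dimethoxyphenylacetic acid
Product: 5 5,7-dihydroxy-2',4'-dimethoxyisoflavone, via deoxybenzoin 3 (not isolated), via enaminone 4 (not isolated)
Conditions: BF3·OEt2 (neat, as solvent), 80 °C, 2 h; then DMF, MsCl (3 equiv), 55 → 70 °C, 2 h; ice-water
Reagents that add atoms: N,N-dimethylformamide, CN(C)C=O
Why: BF3-promoted Friedel–Crafts C-acylation of the very electron-rich phloroglucinol gives deoxybenzoin 3 as its BF2 chelate, the DMF/MsCl Vilsmeier-type reagent aminomethylenates its methylene to enaminone 4, and ring C closes by O1–C2 bond formation (addition–elimination of the ortho phenol with loss of dimethylamine); this is the established one-pot deoxybenzoin synthesis of 5,7-dihydroxyisoflavones, the aryl methyl ethers survive BF3, and no stereocentre is formed.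

Step 2
Reactants: 5 5,7-dihydroxy-2',4'-dimethoxyisoflavone
Product: 6 2'-hydroxygenistein (5,7,2',4'-tetrahydroxyisoflavone)
Conditions: BBr3 (6 equiv), CH2Cl2, −78 °C → rt, 16 h; then H2O, 0 °C
Reagents that add atoms: none
Why: BBr3 cleaves both aryl methyl ethers (Lewis-acid-assisted SN2 demethylation), while the chromone and the free phenols (borates until hydrolysis) are inert and no other acid-labile group is present yet; no stereocentre is formed.

Step 3
Reactants: 6 2'-hydroxygenistein
Product: 9 target, via prenyl ether 7 (not isolated), via dienone 8 (not isolated)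
Conditions: KOt-Bu (2.05 equiv), DMF, Ar, 0 °C; prenyl bromide (1.0 equiv), −20 → 0 °C; KOt-Bu (1.0 equiv), 90 °C, 3 h; cold 1 M HCl
Reagents that add atoms: prenyl bromide (1-bromo-3-methylbut-2-ene), CC(C)=CCBr
Why: Proposed new method: a base-gated one-flask O-prenylation/oxido-accelerated aromatic Claisen rearrangement of an unprotected polyphenol — with 2.05 equiv of base only the two most acidic phenols (7-OH and 4'-OH) are ionised, and the 4'-phenoxide, less delocalised and more nucleophilic than the vinylogous-carboxylate 7-phenoxide, takes the prenyl group by SN2 to make the key C4'–O bond of 7; the third equivalent of base then ionises the 2'-OH, whose oxido group is para to C5' and raises the electron density there, so the [3,3] shift should deliver the CMe2 terminus to the unhindered C5' (not to C3', flanked by two oxygens) and give dienone 8 as a stabilised beta-diketonate that tautomerises to the arene, at a temperature well below that needed by the neutral ether; all base is held as phenoxide, so no free alkoxide is left to open the pyranone or eliminate isoprene; the closest known reactions are the dianion-controlled 4'-O-alkylation of daidzein-type isoflavones, the water- or Lewis-acid-accelerated Claisen rearrangement of aryl prenyl ethers to ortho-(1,1-dimethylallyl)phenols, and the alkoxide-accelerated oxy-Cope rearrangement; the product has no stereocentre.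

**Compound list**

1 | phloroglucinol (benzene-1,3,5-triol) | Oc1cc(O)cc(O)c1 | starting material
2 | 2,4-dimethoxyphenylacetic acid | COc1ccc(CC(=O)O)c(OC)c1 | starting material
3 | deoxybenzoin: 2-(2,4-dimethoxyphenyl)-1-(2,4,6-trihydroxyphenyl)ethan-1-one (formed in the flask) | COc1ccc(CC(=O)c2c(O)cc(O)cc2O)c(OC)c1 | intermediate
4 | enaminone: 3-(dimethylamino)-2-(2,4-dimethoxyphenyl)-1-(2,4,6-trihydroxyphenyl)prop-2-en-1-one (formed in the flask; alkene geometry not defined, either isomer cyclises) | CN(C)C=C(C(=O)c1c(O)cc(O)cc1O)c1ccc(OC)cc1OC | intermediate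
5 | 5,7-dihydroxy-2',4'-dimethoxyisoflavone: 3-(2,4-dimethoxyphenyl)-5,7-dihydroxy-4H-chromen-4-one | COc1ccc(-c2coc3cc(O)cc(O)c3c2=O)c(OC)c1 | intermediate
6 | 2'-hydroxygenistein: 3-(2,4-dihydroxyphenyl)-5,7-dihydroxy-4H-chromen-4-one | O=c1c(-c2ccc(O)cc2O)coc2cc(O)cc(O)c12 | intermediate
7 | prenyl ether: 5,7-dihydroxy-3-[2-hydroxy-4-(3-methylbut-2-en-1-yloxy)phenyl]-4H-chromen-4-one (formed in the flask as its potassium phenoxide, shown neutral) | CC(C)=CCOc1ccc(-c2coc3cc(O)cc(O)c3c2=O)c(O)c1 | intermediate
8 | dienone: ring B as 3-hydroxy-6-(2-methylbut-3-en-2-yl)cyclohexa-2,4-dien-1-one carrying the 5,7-dihydroxychromon-3-yl group at C4 (formed in the flask as its oxido form, shown neutral; racemic transient sp3 carbon, lost on tautomerisation) | C=CC(C)(C)C1C=C(c2coc3cc(O)cc(O)c3c2=O)C(O)=CC1=O | intermediate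
9 | 3-[2,4-dihydroxy-5-(2-methylbut-3-en-2-yl)phenyl]-5,7-dihydroxy-4H-chromen-4-one (achiral) | C=CC(C)(C)c1cc(-c2coc3cc(O)cc(O)c3c2=O)c(O)cc1O | target

**Step count and risks**

Total step count: 3. Longest linear sequence: 3 steps (from 1 or 2 to 9).

Steps most likely to fail, in order: step 3, step 1, step 2.

Step 3 (the proposed one-flask O-prenylation/oxido-accelerated Claisen rearrangement). The risks are alkylation at 7-O or 2'-O instead of 4'-O, a [3,3] shift that stays slow at 90 °C, a shift to C3', and base-induced damage to the pyranone by the 2'-oxido group. The fallback uses only known chemistry, sets out from 6 and comes back at 9. Compound 6 is acylated at its most acidic 7-OH (PivCl 1.0 equiv, Et3N, THF, 0 °C) to give 7-O-pivaloyl-2'-hydroxygenistein F1. A Mitsunobu etherification with 3-methylbut-2-en-1-ol (PPh3, DIAD, THF, 0 °C) alkylates the most acidic and least hindered remaining phenol to give 7-O-pivaloyl-4'-O-prenyl-2'-hydroxygenistein F2. The neutral, water-accelerated thermal Claisen rearrangement (EtOH–H2O 4:1, 130 °C, sealed tube) gives the 7-O-pivaloyl derivative of the target, F3, and K2CO3 in MeOH at rt removes the pivaloyl group to return 9.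

Step 1 (one-pot acylation and ring closure). The risks are incomplete C-acylation in BF3·OEt2 and a messy formylation when the deoxybenzoin is carried on crude. The fallback sets out from 1 and comes back at 5. A Hoesch reaction of 1 with bought 2,4-dimethoxyphenylacetonitrile F4 (ZnCl2, HCl gas, Et2O, 0 °C) precipitates ketiminium chloride F5, which boiling water hydrolyses to deoxybenzoin 3, now isolated and crystallised. Heating 3 with N,N-dimethylformamide dimethyl acetal in THF at reflux gives enaminone 4 under neutral conditions, and 4 closes to 5 on mildly acidic work-up.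

Step 2 (double demethylation). The risks are incomplete cleavage of the hindered 2'-methyl ether and poor solubility of the boron complexes. The fallback sets out from 2 and comes back at 6, so no methyl ether has to be cleaved on the isoflavone. Compound 2 is demethylated first (48% aq. HBr, AcOH, reflux), and the freed acid lactonises to 6-hydroxybenzofuran-2(3H)-one F6. F6 acylates 1 with ring opening in BF3·OEt2 (80 °C) to give 2-(2,4-dihydroxyphenyl)-1-(2,4,6-trihydroxyphenyl)ethan-1-one F7 in the flask. DMF/MsCl then converts F7 through 3-(dimethylamino)-2-(2,4-dihydroxyphenyl)-1-(2,4,6-trihydroxyphenyl)prop-2-en-1-one F8 into 6.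

**Further compounds**

F1 | step 3 | 7-O-pivaloyl-2'-hydroxygenistein | CC(C)(C)C(=O)Oc1cc(O)c2c(c1)occ(-c1ccc(O)cc1O)c2=O
F2 | step 3 | 7-O-pivaloyl-4'-O-prenyl-2'-hydroxygenistein | CC(C)=CCOc1ccc(-c2coc3cc(OC(=O)C(C)(C)C)cc(O)c3c2=O)c(O)c1
F3 | step 3 | 7-O-pivaloyl derivative of the target | C=CC(C)(C)c1cc(-c2coc3cc(OC(=O)C(C)(C)C)cc(O)c3c2=O)c(O)cc1O
F4 | step 1 | 2,4-dimethoxyphenylacetonitrile (bought) | COc1ccc(CC#N)c(OC)c1
F5 | step 1 | 2-(2,4-dimethoxyphenyl)-1-(2,4,6-trihydroxyphenyl)ethan-1-iminium chloride | COc1ccc(CC(=[NH2+])c2c(O)cc(O)cc2O)c(OC)c1.[Cl-]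
F6 | step 2 | 6-hydroxybenzofuran-2(3H)-one | O=C1Cc2ccc(O)cc2O1
F7 | step 2 | 2-(2,4-dihydroxyphenyl)-1-(2,4,6-trihydroxyphenyl)ethan-1-one | O=C(Cc1ccc(O)cc1O)c1c(O)cc(O)cc1O
F8 | step 2 | 3-(dimethylamino)-2-(2,4-dihydroxyphenyl)-1-(2,4,6-trihydroxyphenyl)prop-2-en-1-one | CN(C)C=C(C(=O)c1c(O)cc(O)cc1O)c1ccc(O)cc1O
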